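All constants come from no measurement; what happens was integrated by code.

Follow one batch of intermediate.

| flask | starting material | reagent | time | remark |
|---|---|---|---|---|
| north | 0.012 M (fed, over 12 min) | 0.100 M | 80 min | the fed solution adds 0.10 times the starting volume |
| south | 0.030 M (fed, over 12 min) | 0.100 M | 80 min | the fed solution adds 0.10 times the starting volume |
| east | 0.10 M (fed, over 12 min) | 0.100 M | 80 min | the fed solution adds 0.10 times the starting volume |
| north-east | 0.30 M (fed, over 12 min) | 0.100 M | 80 min | the fed solution adds 0.10 times the starting volume |
| north-west | 1.0 M (fed, over 12 min) | 0.100 M | 80 min | the fed solution adds 0.10 times the starting volume |

    starting material + reagent → intermediate + by-product (k1 = 23.0 M⁻¹ min⁻¹)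
    intermediate → target (k2 = 0.0292 min⁻¹)
    target → over-reaction product (k3 = 0.0414 min⁻¹)

- [target] at the end for north, south, east, north-east, north-west, in this order
- the shape of the row from first to last (hardly changes / falls, then rises / rises all the way / falls all the way / rises, then falls)

- amounts are per litre of the starting volume; all of the dose is in the solution fed
- "hardly changes" means that all values lie within two and a half points (for a concentration: within two and a half percent of the largest)
- run time (north): 80 min

With reagent as charged, starting material has a half-life of 0.301 min, far shorter than the feed of 12 min. So, while reagent lasts, each dose soon becomes intermediate, and two first-order lags in series follow it: intermediate to target, target to over-reaction product. Call a the constant of the middle step and b that of the last. Of a batch born a time τ before the end, the part standing as target is g(τ) = a/(b − a) · (e^(−aτ) − e^(−bτ)), which we call the passage fraction; at τ = 80 min it is 0.144.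

Both ends of the row can be solved in the head. At the lean end, reagent outlasts the charge, so the average batch is born at mid-feed, with τ = 74.0 min, and there the fraction is larger, 0.164. Dividing by the final volume, 1.10 of the starting one, north gives 0.00179 M and south 0.00447 M, in proportion to the charge. At the rich end, reagent is the limiting reagent, so the intermediate made is capped at 0.100 M. The dose in north-west matches that reagent after 1.20 min, so nearly from the start the batch has the full age, and we get 0.0131 M. East, with charge equal to reagent, is where the two ends meet, and the lean rule gives it 0.0149 M. North-east, matched after 4.00 min, we place between 0.0131 M and 0.0149 M. We therefore commit to a row that rises to east and then sinks gently.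

The forecast gave 0.00181 M, 0.00453 M, 0.0154 M, 0.0141 M and 0.0134 M, shape rises, then falls, holding for the richer flasks that “reagent is limiting and used up early”.

The simulation gives 0.00181 M, 0.00453 M, 0.0154 M, 0.0140 M and 0.0135 M, shape rises, then falls, turning at 0.10 M; east stands above our 0.0149 M, and north-west above our 0.0131 M.

The last step is the largest single effect on target in north-west: without it, north-west ends at 0.0818 M of target instead of 0.0135 M, a factor of 6.07, and the shape changes. Taking b away turns the passage fraction into one minus e^(−aτ), so we expect a factor of 6.26 in north-west. With τ = 74.0 min the same reckoning gives 5.40 for north, and taking the last step away there moves target from 0.00181 M to 0.00963 M, a factor of 5.32.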